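**Plan**

- Retrosynthesis: the two phenols are unmasked from benzyl ethers last, and the C2–H and C3–H bonds of ring C are traced back (through the flavan-4-ol) to a C2=C3 flavone.
- Ring C of that flavone is a 4-pyranone fused to ring A at C4a–C8a. Its bonds C4a–C4, C4–C3 and O1–C2 are cut together: C4a carries iodine, C8a the free hydroxyl, C4 is carbon monoxide and C3–C2–phenyl is phenylacetylene.
- The iodophenol goes back to a 4-(piperidin-2-yl)phenol whose two positions ortho to the hydroxyl are equivalent. The piperidine is cut at N–CH3, N1'–C6' and C2'–C3' to formaldehyde, a 4-chlorobutyl Grignard reagent and the N-sulfinyl imine of a 2,6-bis(benzyloxy)-4-silyloxybenzaldehyde.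
- Forward: formylation and silylation of 3,5-bis(benzyloxy)phenol, imine formation, chain attachment, piperidine closure, N-methylation, desilylation, iodination; then ring C closes as the flavone, is hydrogenated and reoxidised, and the benzyl ethers are removed.
- Stereochemistry: piperidine C2' (R) comes from tert-butanesulfinamide in the Grignard addition; flavanone C2 (S) comes from the chiral ruthenium–carbene hydrogenation catalyst.

Key step: step 9

Assumption: the (R,R) antipode of the carbene precursor SINpEt·HBF4 (1,3-bis[1-(naphthalen-1-yl)ethyl]-4,5-dihydroimidazolium tetrafluoroborate) is taken as the one that adds hydrogen to the C2 face leading to the (2S) series; if the sense is the reverse, the (S,S) salt is used with no other change.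

**Route**

Step 1
Reactants: 1 3,5-bis(benzyloxy)phenol
Product: 3 2,6-bis(benzyloxy)-4-hydroxybenzaldehyde, via aryl iminium chloride 2 (not isolated)
Conditions: POCl3 (1.2 equiv), DMF, MeCN, 0 °C to rt; then ice–H2O, 50 °C
Reagents that add atoms: N,N-dimethylformamide, CN(C)C=O; water, O
Why: Vilsmeier–Haack formylation of a 3,5-dialkoxyphenol is known to favour the position para to the free hydroxyl (here flanked by the two benzyloxy groups), and the minor hydrogen-bonded ortho-formyl isomer should be removable by chromatography.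

Step 2
Reactants: 3 2,6-bis(benzyloxy)-4-hydroxybenzaldehyde
Product: 4 2,6-bis(benzyloxy)-4-(triisopropylsilyloxy)benzaldehyde
Conditions: TIPSCl, imidazole, DMF, rt
Reagents that add atoms: triisopropylsilyl chloride, CC(C)[Si](Cl)(C(C)C)C(C)C
Why: Silylation of the single acidic para-hydroxyl masks it as a hindered silyl ether that should survive the Grignard, acid and carbonate steps and can later be removed without touching the benzyl ethers.

Step 3
Reactants: 4 2,6-bis(benzyloxy)-4-(triisopropylsilyloxy)benzaldehyde; 5 tert-butanesulfinamide of the handedness that gives the (R) benzylic centre in step 4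
Product: 6 (E)-N-[2,6-bis(benzyloxy)-4-(triisopropylsilyloxy)benzylidene]-2-methylpropane-2-sulfinamide
Conditions: Ti(OEt)4 (2.5 equiv), THF, 65 °C
Reagents that add atoms: none
Why: Ellman condensation with Ti(OEt)4 as Lewis acid and water scavenger converts even hindered, electron-rich benzaldehydes into the (E)-N-sulfinyl aldimine without disturbing the sulfur stereocentre.

Step 4
Reactants: 6 the N-sulfinyl aldimine; 7 1-bromo-4-chlorobutane
Product: 9 N-[(R)-1-[2,6-bis(benzyloxy)-4-(triisopropylsilyloxy)phenyl]-5-chloropentyl]-2-methylpropane-2-sulfinamide, via 4-chlorobutylmagnesium bromide 8 (not isolated)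
Conditions: 7, Mg, THF, 30 °C; then 6, CH2Cl2, −48 °C to rt; aq NH4Cl
Reagents that add atoms: none
Why: Diastereoselective Grignard addition to an Ellman sulfinimine in a non-coordinating solvent should pass through the six-membered chair transition state with magnesium on the sulfinyl oxygen and tert-butyl equatorial, so with the appropriate auxiliary enantiomer the alkyl group is delivered to the Re face of the sulfinyl aldimine and sets the (R) benzylic centre, the minor diastereomer being removed by chromatography at this stage.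

Step 5
Reactants: 9 the sulfinamide, (R) at carbon
Product: 11 (R)-2-[2,6-bis(benzyloxy)-4-(triisopropylsilyloxy)phenyl]piperidine, via amino chloride hydrochloride 10 (not isolated)
Conditions: HCl (4 M in dioxane), MeOH, 0 °C; evaporate; K2CO3, NaI (10 mol%), MeCN, 70 °C
Reagents that add atoms: none
Why: Acidic methanolysis of the N–S bond (standard removal of the Ellman auxiliary) frees the primary amine, which after neutralisation should close the piperidine by 6-exo-tet N-alkylation of the primary chloride without touching the benzylic stereocentre.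

Step 6
Reactants: 11 the 2-arylpiperidine
Product: 13 (R)-2-[2,6-bis(benzyloxy)-4-(triisopropylsilyloxy)phenyl]-1-methylpiperidine, via iminium acetate 12 (not isolated)
Conditions: 37% aq HCHO, NaBH(OAc)3, AcOH, ClCH2CH2Cl, rt
Reagents that add atoms: formaldehyde, C=O
Why: Reductive amination with formaldehyde and NaBH(OAc)3 should methylate the secondary amine once through the iminium ion, the phenol being kept silylated so that Mannich aminomethylation of the electron-rich ring cannot compete.

Step 7
Reactants: 13 the N-methylpiperidine silyl ether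
Product: 14 3,5-bis(benzyloxy)-4-[(R)-1-methylpiperidin-2-yl]phenol
Conditions: TBAF, THF, 0 °C; H2O
Reagents that add atoms: none
Why: Fluoride cleavage of an aryl triisopropylsilyl ether is fast and selective and should leave the benzyl ethers and the tertiary amine untouched.

Step 8
Reactants: 14 3,5-bis(benzyloxy)-4-[(R)-1-methylpiperidin-2-yl]phenol
Product: 15 3,5-bis(benzyloxy)-2-iodo-4-[(R)-1-methylpiperidin-2-yl]phenol
Conditions: NIS (1.0 equiv), TFA (1.1 equiv), MeCN, −20 to 0 °C
Reagents that add atoms: N-iodosuccinimide, O=C1CCC(=O)N1I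
Why: Electrophilic aromatic iodination of the activated phenol can occur only at the two equivalent positions ortho to the hydroxyl (para is blocked), one equivalent of NIS should give the mono-iodide, and protonation of the amine by TFA suppresses N-iodination and ipso fragmentation.

Step 9
Reactants: 15 3,5-bis(benzyloxy)-2-iodo-4-[(R)-1-methylpiperidin-2-yl]phenol; 16 phenylacetylene; 17 carbon monoxide
Product: 20 5,7-bis(benzyloxy)-6-[(R)-1-methylpiperidin-2-yl]-2-phenyl-4H-chromen-4-one, via ynone 18 (not isolated), via enaminone 19 (not isolated)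
Conditions: PdCl2(dppf) (5 mol%), CO (10 bar), 16 (1.5 equiv), Et2NH, 80 °C
Reagents that add atoms: none
Why: PdCl2(dppf), a divalent palladium precatalyst, is reduced in situ to zerovalent palladium, which inserts into the C4a–I bond of 15; CO insertion gives the aroylpalladium species, and coupling with the acetylide formed from 16 and diethylamine delivers ynone 18, creating C4a–C4 and C4–C3. Diethylamine then adds to the alkyne carbon remote from the carbonyl to give enaminone 19, and the ortho phenol displaces the amine at that carbon by addition–elimination, forming O1–C2 and closing ring C in a net 6-endo sense. The closest known reaction type is the palladium-catalysed carbonylative annulation of 2-iodophenols with terminal alkynes to flavones, a carbonylative Sonogashira coupling followed by amine-relayed cyclisation. No stereocentre is formed, and the (R) centre of the piperidine should pass through unchanged at this moderate temperature. The step needs carbonylation to outrun direct alkyne coupling, which CO pressure secures, and 6-endo rather than 5-exo (aurone) closure, which the secondary amine enforces through 19. The 6-substitution pattern is fixed beforehand, because iodine in 15 sits ortho to the only free hydroxyl, so the pyranone must fuse with the piperidine para to O1.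

Step 10
Reactants: 20 the bis(benzyloxy)flavone
Product: 22 (2S,4S)-5,7-bis(benzyloxy)-6-[(R)-1-methylpiperidin-2-yl]-2-phenylchroman-4-ol, via flavanone 21 (not isolated)
Conditions: Ru(2-methylallyl)2(cod) (5 mol%), (R,R)-SINpEt·HBF4 (10 mol%), KOt-Bu (15 mol%), n-hexane/toluene, H2 (100 bar), 40 °C
Reagents that add atoms: none
Why: Asymmetric hydrogenation of flavones with a chiral ruthenium–N-heterocyclic carbene catalyst reduces C2=C3 and then C4=O from the same face, so the carbene ligand should set C2 as (S) under catalyst control (the remote piperidine centre having little influence) and the cis (4S) carbinol follows from the C2 centre.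

Step 11
Reactants: 22 the cis-flavan-4-ol
Product: 21 (S)-5,7-bis(benzyloxy)-6-[(R)-1-methylpiperidin-2-yl]-2-phenylchroman-4-one
Conditions: Dess–Martin periodinane, NaHCO3, CH2Cl2, 0 °C to rt
Reagents that add atoms: none
Why: Buffered Dess–Martin oxidation of the benzylic secondary alcohol erases the C4 centre, converges any 21 left over from step 10, and avoids both the acid that would ionise the electron-rich flavan-4-ol and the base that would open ring C and racemise C2.

Step 12
Reactants: 21 the (S)-bis(benzyloxy)flavanone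
Product: 23 (S)-5,7-dihydroxy-6-[(R)-1-methylpiperidin-2-yl]-2-phenylchroman-4-one
Conditions: H2 (1 atm), Pd/C (10%), EtOAc/MeOH, rt
Reagents that add atoms: none
Why: Catalytic hydrogenolysis cleaves both aryl benzyl ethers under neutral conditions, avoiding the acid- or base-induced ring opening that would racemise C2 and the quinone-methide pathway that would epimerise the piperidine centre, and it is stopped at full debenzylation before the aryl ketone or the benzylic C2–O1 bond is attacked.

**Compound list**

1 | 3,5-bis(benzyloxy)phenol | Oc1cc(OCc2ccccc2)cc(OCc2ccccc2)c1 | starting material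
2 | N-[2,6-bis(benzyloxy)-4-hydroxybenzylidene]-N-methylmethanaminium chloride | C[N+](C)=Cc1c(OCc2ccccc2)cc(O)cc1OCc1ccccc1.[Cl-] | intermediate
3 | 2,6-bis(benzyloxy)-4-hydroxybenzaldehyde | O=Cc1c(OCc2ccccc2)cc(O)cc1OCc1ccccc1 | intermediate
4 | 2,6-bis(benzyloxy)-4-(triisopropylsilyloxy)benzaldehyde | O=Cc1c(OCc2ccccc2)cc(O[Si](C(C)C)(C(C)C)C(C)C)cc1OCc1ccccc1 | intermediate
5 | tert-butanesulfinamide (one enantiomer; sulfur drawn without its configuration here and in 6, 9 and F7) | CC(C)(C)S(=O)N | starting material
6 | (E)-N-[2,6-bis(benzyloxy)-4-(triisopropylsilyloxy)benzylidene]-2-methylpropane-2-sulfinamide | CC(C)(C)S(=O)/N=C/c1c(OCc2ccccc2)cc(O[Si](C(C)C)(C(C)C)C(C)C)cc1OCc1ccccc1 | intermediate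
7 | 1-bromo-4-chlorobutane | ClCCCCBr | starting material
8 | 4-chlorobutylmagnesium bromide | ClCCCC[Mg]Br | intermediate
9 | N-[(R)-1-[2,6-bis(benzyloxy)-4-(triisopropylsilyloxy)phenyl]-5-chloropentyl]-2-methylpropane-2-sulfinamide | CC(C)(C)S(=O)N[C@H](CCCCCl)c1c(OCc2ccccc2)cc(O[Si](C(C)C)(C(C)C)C(C)C)cc1OCc1ccccc1 | intermediate
10 | (R)-1-[2,6-bis(benzyloxy)-4-(triisopropylsilyloxy)phenyl]-5-chloropentan-1-amine hydrochloride | Cl.N[C@H](CCCCCl)c1c(OCc2ccccc2)cc(O[Si](C(C)C)(C(C)C)C(C)C)cc1OCc1ccccc1 | intermediate
11 | (R)-2-[2,6-bis(benzyloxy)-4-(triisopropylsilyloxy)phenyl]piperidine | N1CCCC[C@@H]1c1c(OCc2ccccc2)cc(O[Si](C(C)C)(C(C)C)C(C)C)cc1OCc1ccccc1 | intermediate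
12 | (R)-2-[2,6-bis(benzyloxy)-4-(triisopropylsilyloxy)phenyl]-1-methylidenepiperidin-1-ium acetate | C=[N+]1CCCC[C@@H]1c1c(OCc2ccccc2)cc(O[Si](C(C)C)(C(C)C)C(C)C)cc1OCc1ccccc1.CC(=O)[O-] | intermediate
13 | (R)-2-[2,6-bis(benzyloxy)-4-(triisopropylsilyloxy)phenyl]-1-methylpiperidine | CN1CCCC[C@@H]1c1c(OCc2ccccc2)cc(O[Si](C(C)C)(C(C)C)C(C)C)cc1OCc1ccccc1 | intermediate
14 | 3,5-bis(benzyloxy)-4-[(R)-1-methylpiperidin-2-yl]phenol | CN1CCCC[C@@H]1c1c(OCc2ccccc2)cc(O)cc1OCc1ccccc1 | intermediate
15 | 3,5-bis(benzyloxy)-2-iodo-4-[(R)-1-methylpiperidin-2-yl]phenol | CN1CCCC[C@@H]1c1c(OCc2ccccc2)cc(O)c(I)c1OCc1ccccc1 | intermediate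
16 | phenylacetylene | C#Cc1ccccc1 | starting material
17 | carbon monoxide | [C-]#[O+] | starting material
18 | 1-[2,4-bis(benzyloxy)-6-hydroxy-3-[(R)-1-methylpiperidin-2-yl]phenyl]-3-phenylprop-2-yn-1-one | CN1CCCC[C@@H]1c1c(OCc2ccccc2)cc(O)c(C(=O)C#Cc2ccccc2)c1OCc1ccccc1 | intermediate
19 | (E)-1-[2,4-bis(benzyloxy)-6-hydroxy-3-[(R)-1-methylpiperidin-2-yl]phenyl]-3-(diethylamino)-3-phenylprop-2-en-1-one (drawn as E; either geometry cyclises) | CN1CCCC[C@@H]1c1c(OCc2ccccc2)cc(O)c(C(=O)/C=C(/N(CC)CC)c2ccccc2)c1OCc1ccccc1 | intermediate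
20 | 5,7-bis(benzyloxy)-6-[(R)-1-methylpiperidin-2-yl]-2-phenyl-4H-chromen-4-one | CN1CCCC[C@@H]1c1c(OCc2ccccc2)cc2oc(-c3ccccc3)cc(=O)c2c1OCc1ccccc1 | intermediate
21 | (S)-5,7-bis(benzyloxy)-6-[(R)-1-methylpiperidin-2-yl]-2-phenylchroman-4-one | CN1CCCC[C@@H]1c1c(OCc2ccccc2)cc2c(c1OCc1ccccc1)C(=O)C[C@@H](c1ccccc1)O2 | intermediate
22 | (2S,4S)-5,7-bis(benzyloxy)-6-[(R)-1-methylpiperidin-2-yl]-2-phenylchroman-4-ol | CN1CCCC[C@@H]1c1c(OCc2ccccc2)cc2c(c1OCc1ccccc1)[C@@H](O)C[C@@H](c1ccccc1)O2 | intermediate
23 | (S)-5,7-dihydroxy-6-[(R)-1-methylpiperidin-2-yl]-2-phenylchroman-4-one | CN1CCCC[C@@H]1c1c(O)cc2c(c1O)C(=O)C[C@@H](c1ccccc1)O2 | target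

**Step count**

Total: 12 steps. Longest linear sequence: 12 steps, from 1 to 23.

**Steps most likely to fail**

Step 10. The basic nitrogen may inhibit the ruthenium catalyst, reduction may stop early or go on into the arenes, and facial selectivity at C2 may be poor if catalyst and piperidine centre are mismatched. The fallback sets out from flavone 20 and gives up catalyst control. Conjugate hydride reduction with LiBH(s-Bu)3 in THF at −78 °C should give the flavanone as both C2 epimers, 21 and (R)-5,7-bis(benzyloxy)-6-[(R)-1-methylpiperidin-2-yl]-2-phenylchroman-4-one F1. Because the piperidine centre is fixed, these are diastereomers and should be separable by chromatography or crystallisation, and the route is rejoined at 21.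

Step 9. Oxidative addition into the doubly ortho-substituted, electron-rich C–I bond may be slow; direct alkynylation or aminocarbonylation by diethylamine may outrun the CO/alkyne sequence; closure may go 5-exo; and the para-hydroxybenzylic amine may be lost on heating through a quinone methide. The fallback sets out from iodophenol 15 and builds ring C without CO. Stille coupling with tributyl(1-ethoxyvinyl)stannane (Pd(PPh3)4, toluene, 90 °C) should give 3,5-bis(benzyloxy)-2-(1-ethoxyvinyl)-4-[(R)-1-methylpiperidin-2-yl]phenol F2. Dilute aqueous HCl hydrolyses it to 1-[2,4-bis(benzyloxy)-6-hydroxy-3-[(R)-1-methylpiperidin-2-yl]phenyl]ethanone F3. Claisen–Schmidt condensation with benzaldehyde (KOH, EtOH) gives (E)-1-[2,4-bis(benzyloxy)-6-hydroxy-3-[(R)-1-methylpiperidin-2-yl]phenyl]-3-phenylprop-2-en-1-one F4. Oxidative cyclisation with catalytic I2 in DMSO at 110 °C closes ring C, and the route is rejoined at flavone 20.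

Step 4. Chelation of magnesium by the ortho benzyloxy groups may erode or reverse facial selectivity, and addition to the hindered, electron-rich imine may be sluggish. The fallback sets out from aldehyde 4 and Grignard reagent 8 and sets the centre by C–H instead of C–C bond formation. Addition gives racemic 1-[2,6-bis(benzyloxy)-4-(triisopropylsilyloxy)phenyl]-5-chloropentan-1-ol F5. Dess–Martin oxidation gives 1-[2,6-bis(benzyloxy)-4-(triisopropylsilyloxy)phenyl]-5-chloropentan-1-one F6. Condensation with 5 (Ti(OEt)4, THF, 70 °C) gives N-[1-[2,6-bis(benzyloxy)-4-(triisopropylsilyloxy)phenyl]-5-chloropentylidene]-2-methylpropane-2-sulfinamide F7. Diastereoselective reduction at −78 °C then gives the sulfinamide: LiBH(s-Bu)3 and NaBH4 give opposite senses with N-sulfinyl ketimines, so the hydride is chosen to give the (R)-carbon diastereomer with the enantiomer of 5 in use, and the route is rejoined at 9.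

**Further compounds**

F1 | step 10 | (R)-5,7-bis(benzyloxy)-6-[(R)-1-methylpiperidin-2-yl]-2-phenylchroman-4-one | CN1CCCC[C@@H]1c1c(OCc2ccccc2)cc2c(c1OCc1ccccc1)C(=O)C[C@H](c1ccccc1)O2
F2 | step 9 | 3,5-bis(benzyloxy)-2-(1-ethoxyvinyl)-4-[(R)-1-methylpiperidin-2-yl]phenol | CN1CCCC[C@@H]1c1c(OCc2ccccc2)cc(O)c(C(=C)OCC)c1OCc1ccccc1
F3 | step 9 | 1-[2,4-bis(benzyloxy)-6-hydroxy-3-[(R)-1-methylpiperidin-2-yl]phenyl]ethanone | CN1CCCC[C@@H]1c1c(OCc2ccccc2)cc(O)c(C(C)=O)c1OCc1ccccc1
F4 | step 9 | (E)-1-[2,4-bis(benzyloxy)-6-hydroxy-3-[(R)-1-methylpiperidin-2-yl]phenyl]-3-phenylprop-2-en-1-one | CN1CCCC[C@@H]1c1c(OCc2ccccc2)cc(O)c(C(=O)/C=C/c2ccccc2)c1OCc1ccccc1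
F5 | step 4 | 1-[2,6-bis(benzyloxy)-4-(triisopropylsilyloxy)phenyl]-5-chloropentan-1-ol (racemic) | OC(CCCCCl)c1c(OCc2ccccc2)cc(O[Si](C(C)C)(C(C)C)C(C)C)cc1OCc1ccccc1
F6 | step 4 | 1-[2,6-bis(benzyloxy)-4-(triisopropylsilyloxy)phenyl]-5-chloropentan-1-one | O=C(CCCCCl)c1c(OCc2ccccc2)cc(O[Si](C(C)C)(C(C)C)C(C)C)cc1OCc1ccccc1
F7 | step 4 | N-[1-[2,6-bis(benzyloxy)-4-(triisopropylsilyloxy)phenyl]-5-chloropentylidene]-2-methylpropane-2-sulfinamide (C=N geometry not fixed) | CC(C)(C)S(=O)N=C(CCCCCl)c1c(OCc2ccccc2)cc(O[Si](C(C)C)(C(C)C)C(C)C)cc1OCc1ccccc1
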